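Which flask ends with the longer chains, dusk or dawn?

| setting | dusk | dawn |
|---|---|---|
| free monomer | 0.11 M | 0.11 M |
| initiator | 0.55 mM | 0.40 mM |
| time | 80 min | 80 min |

    free monomer + living end → monomer in chains + living end, rate k1*[living end]*[free monomer] (k1 = 33 M⁻¹ s⁻¹)
    free monomer + initiator → living end + monomer in chains (k2 = 0.088 M⁻¹ s⁻¹)
    initiator → spent initiator B (k3 = 0.016 s⁻¹)
    living end + free monomer → dead end A (k4 = 0.11 M⁻¹ s⁻¹)

* which of the two ends with the longer chains by the average number of monomer units in a chain (chains begun, living or dead) ("neither" if they lie within 10%) (dusk / dawn / neither)
* average number of monomer units in a chain (chains begun, living or dead) at the end, dusk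
* average number of monomer units in a chain (chains begun, living or dead) at the end, dawn

- the average divides the monomer in chains by the number of chains begun, living and dead together
- run time (dusk): 80 min

**In the flask.** You take over free monomer and initiator, stirred together. Initiator goes two ways in either flask, and its decay to spent initiator B, at 0.016 s⁻¹, outruns chain starting at the charge, at 0.00968 s⁻¹. With c(free monomer) held at its charge, I reckon that 37.7% of the initiator begins chains.

**What you'll find.** Propagation and death both run on c(living end) times c(free monomer), so their rates stand in the ratio of their constants, whatever those concentrations are. Add the unit set at initiation and you have the chain yield, the monomer units a chain holds on average when its end has died, or kinetic chain length: 301. Work with the fraction left: chains begun times chain yield, taken from the charge, leaves by my reckoning 43.3% of the free monomer at dusk and 58.7% at dawn.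

**Don't touch.** Don't change the initiator charge to change the length: the chain yield holds no initiator term. I expect 301 in both flasks. Don't read early either: at dusk's fraction left, a living end's half-life is 2.21 min, far inside the 80 min run.

**The forecast.** It gives 301 at dusk, 301 at dawn and neither as the longer, as I do, on the ground that “they die within a few minutes”.

**The result.** The flask gives 301 at dusk and 301 at dawn, so the longer is neither. Dusk already read 288 after 8.00 min. Now take a neighbour of dawn charged with 0.0010 M of initiator: its dead end A stands at 0.307% of the free monomer charged, which times the chain yield makes 92.4%. That neighbour ends with 92.3% as monomer in chains, at an average of 301.

(All constants were chosen freely; what happens was integrated by code.)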